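**Retrosynthetic overview**
1. Late stage from the cycloadduct: second C4 methyl by enolate methylation, C3 ketone to the axial acetate, C1–B to C1–OH, ketal to the C15 ketone, C17 carbinol to the C16=C17 methylene.
2. Key disconnection: C1–C2 and C5–C10, made in one intramolecular Diels–Alder reaction that closes ring A (six-membered) and ring B (ten-membered) together from an open-chain triene carried on ring D.
3. Enabling feature: ring A holds a 2-oxygenated diene retron (C2=C3(O)–C4=C5) and an enone dienophile retron (C9 ketone on C10=C1, the C1 oxygen masked as boron). Its C5–C10 bond is also the fusion bond of ring B, whose far side is turned back by the 1,3-bridging cyclopentene C8=C14–C13 of ring D.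
4. Triene assembly on ring D: diene arm at C8 by formylation, Brown allylation (sets C7), cross-metathesis and enol silylation; dienophile arm at C11 by Fukuyama coupling; C13 bought with (S)-4-silyloxycyclopentenone.
5. Ring order: D (purchased), then A and B together (key step). C1, C5 and C10 arise in the key step, C3 by substrate-controlled reduction.

Key step: step 17

Remark: atom numbers C1–C20 follow ent-kaurane numbering of the target (C17 exocyclic methylene, C18/C19 gem-dimethyl, C20 methyl on C10) and are used for all intermediates; the target is taken as the (1S,3S,5R,7R,10S,13R) enantiomer.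

**Route**

Step 1
Reactants: 1 prop-2-yn-1-ol
Product: 3 (E)-3-iodo-2-methylprop-2-en-1-ol, via alkenylalane 2 (not isolated)
Conditions: Me3Al, Cp2ZrCl2 (cat.), CH2Cl2, 0 °C → rt; then I2, THF, −30 → 0 °C; H2O
Reagents that add atoms: trimethylaluminium, C[Al](C)C; iodine, II
Why: Negishi zirconium-catalysed carboalumination adds methyl and aluminium syn across the alkyne (methyl to the internal carbon), and iodinolysis with retention should give the E vinyl iodide in which iodine is cis to the future C20 methyl.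

Step 2
Reactants: 3 (E)-3-iodo-2-methylprop-2-en-1-ol
Product: 4 (E)-3-iodo-2-methylprop-2-enoic acid
Conditions: CrO3, H2SO4, acetone–H2O, 0 °C
Reagents that add atoms: water, O
Why: Jones oxidation of the primary allylic alcohol through the aldehyde hydrate should give the acid without touching the vinyl iodide or its geometry.

Step 3
Reactants: 4 (E)-3-iodo-2-methylprop-2-enoic acid
Product: 5 S-ethyl (E)-3-iodo-2-methylprop-2-enethioate
Conditions: EtSH, DCC, DMAP (cat.), CH2Cl2, 0 °C → rt
Reagents that add atoms: ethanethiol, CCS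
Why: Steglich-type carbodiimide coupling should give the thioester needed for the later ketone synthesis.

Step 4
Reactants: 5 S-ethyl (E)-3-iodo-2-methylprop-2-enethioate
Product: 6 S-ethyl (E)-2-methyl-3-(4,4,5,5-tetramethyl-1,3,2-dioxaborolan-2-yl)prop-2-enethioate
Conditions: B2pin2, PdCl2(dppf) (cat.), KOAc, DMSO, 50 °C
Reagents that add atoms: bis(pinacolato)diboron, CC1(C)OB(OC1(C)C)B1OC(C)(C)C(C)(C)O1
Why: Miyaura borylation proceeds with retention of alkene geometry, oxidative addition of zerovalent palladium into the C–I bond being much faster than into the thioester C–S bond, and the acetate base does not cleave the thioester.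

Step 5
Reactants: 7 (S)-4-(tert-butyldimethylsilyloxy)cyclopent-2-en-1-one
Product: 9 (2R,3S,4S)-4-(tert-butyldimethylsilyloxy)-2-(hydroxymethyl)-3-vinylcyclopentan-1-one, via magnesium enolate 8 (not isolated)
Conditions: CH2=CHMgBr, CuBr·SMe2 (cat.), THF, −78 °C; then CH2O (monomeric, THF), −78 °C; H2O
Reagents that add atoms: vinylmagnesium bromide, C=C[Mg]Br; formaldehyde, C=O
Why: Copper-catalysed conjugate addition should deliver the vinyl group (C12, C11) to C13 anti to the C14 silyloxy group, and aldol trapping of the regiodefined enolate with formaldehyde should place C17 on C16 anti to the vinyl group (three-component coupling), so the purchased centre sets C13.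

Step 6
Reactants: 9 (2R,3S,4S)-4-(tert-butyldimethylsilyloxy)-2-(hydroxymethyl)-3-vinylcyclopentan-1-one
Product: 11 (4R,5R)-5-[(triisopropylsilyloxy)methyl]-4-vinylcyclopent-2-en-1-one, via bis-silyl ketone 10 (not isolated)
Conditions: TIPSCl, imidazole, DMAP (cat.), CH2Cl2, 0 °C → rt; then DBU, −20 → 0 °C
Reagents that add atoms: triisopropylsilyl chloride, CC(C)[Si](Cl)(C(C)C)C(C)C
Why: After silylation of the primary alcohol, DBU should remove the unhindered C8 proton and expel silanol from C14 (E1cB β-elimination), which transposes the enone to C8=C14 and keeps the C13 and C16 centres.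

Step 7
Reactants: 11 (4R,5R)-5-[(triisopropylsilyloxy)methyl]-4-vinylcyclopent-2-en-1-one
Product: 12 (4S,5R)-2-iodo-5-[(triisopropylsilyloxy)methyl]-4-vinylcyclopent-2-en-1-one
Conditions: I2, pyridine, CH2Cl2, 0 °C → rt
Reagents that add atoms: iodine, II
Why: Johnson α-iodination (conjugate addition of pyridine, iodination of the enolate, elimination) should place iodine on C8 and leave the isolated vinyl group alone.

Step 8
Reactants: 12 (4S,5R)-2-iodo-5-[(triisopropylsilyloxy)methyl]-4-vinylcyclopent-2-en-1-one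
Product: 13 (8S,9R)-6-iodo-9-[(triisopropylsilyloxy)methyl]-8-vinyl-1,4-dioxaspiro[4.4]non-6-ene
Conditions: (TMSOCH2)2, TMSOTf (cat.), CH2Cl2, −78 → −20 °C
Reagents that add atoms: 1,2-bis(trimethylsilyloxy)ethane, C[Si](C)(C)OCCO[Si](C)(C)C
Why: Noyori ketalisation under aprotic low-temperature conditions should mask C15 as the dioxolane without migration of the C8=C14 bond or epimerisation at the doubly allylic C13.

Step 9
Reactants: 13 (8S,9R)-6-iodo-9-[(triisopropylsilyloxy)methyl]-8-vinyl-1,4-dioxaspiro[4.4]non-6-ene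
Product: 15 (8S,9R)-8-(2-chloroethyl)-6-iodo-9-[(triisopropylsilyloxy)methyl]-1,4-dioxaspiro[4.4]non-6-ene, via alkylzirconocene chloride 14 (not isolated)
Conditions: Cp2Zr(H)Cl, THF, rt; then N-chlorosuccinimide, 0 °C; H2O
Reagents that add atoms: N-chlorosuccinimide, ClN1C(=O)CCC1=O
Why: Schwartz hydrozirconation is selective for the terminal vinyl group and places zirconium on C11 (anti-Markovnikov), and chlorinolysis of the alkylzirconocene should give a primary chloride that survives the organolithium step.

Step 10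
Reactants: 15 (8S,9R)-8-(2-chloroethyl)-6-iodo-9-[(triisopropylsilyloxy)methyl]-1,4-dioxaspiro[4.4]non-6-ene
Product: 17 (8R,9R)-8-(2-chloroethyl)-9-[(triisopropylsilyloxy)methyl]-1,4-dioxaspiro[4.4]non-6-ene-6-carbaldehyde, via vinyllithium 16 (not isolated)
Conditions: t-BuLi (2.1 equiv), Et2O, −78 °C; then DMF, −78 → 0 °C; H2O
Reagents that add atoms: N,N-dimethylformamide, CN(C)C=O
Why: Iodine–lithium exchange on the ketal-protected α-iodoenone (an α-ketovinyl anion equivalent) is much faster at −78 °C than any reaction of the primary chloride, and formylation of the vinyllithium should install C7 as the enal.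

Step 11
Reactants: 17 (8R,9R)-8-(2-chloroethyl)-9-[(triisopropylsilyloxy)methyl]-1,4-dioxaspiro[4.4]non-6-ene-6-carbaldehyde
Product: 19 (1R)-1-{(8R,9R)-8-(2-chloroethyl)-9-[(triisopropylsilyloxy)methyl]-1,4-dioxaspiro[4.4]non-6-en-6-yl}but-3-en-1-ol, via diisopinocampheylborinate 18 (not isolated)
Conditions: (+)-Ipc2B(allyl) (from (−)-α-pinene), Et2O, −78 °C; then NaOH, H2O2, 0 °C
Reagents that add atoms: (+)-B-allyldiisopinocampheylborane, C=CCB([C@H]1C[C@H]2C[C@@H]([C@@H]1C)C2(C)C)[C@H]1C[C@H]2C[C@@H]([C@@H]1C)C2(C)C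
Why: Brown allylboration through a chair Zimmerman–Traxler transition state is reagent-controlled, and this enantiomer of the reagent should add to the Re face of the enal to set C7 as R while bringing in C6 and C5.

Step 12
Reactants: 19 (1R)-1-{(8R,9R)-8-(2-chloroethyl)-9-[(triisopropylsilyloxy)methyl]-1,4-dioxaspiro[4.4]non-6-en-6-yl}but-3-en-1-ol
Product: 20 C7 tert-butyldimethylsilyl ether of 19
Conditions: TBSOTf, 2,6-lutidine, CH2Cl2, −78 → 0 °C
Reagents that add atoms: tert-butyldimethylsilyl triflate, CC(C)(C)[Si](C)(C)OS(=O)(=O)C(F)(F)F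
Why: Silylation of the hindered allylic alcohol with the silyl triflate under lutidine buffering should protect C7–OH without opening the ketal.

Step 13
Reactants: 20 C7 tert-butyldimethylsilyl ether of 19
Product: 21 (3E,6R)-6-(tert-butyldimethylsilyloxy)-6-{(8R,9R)-8-(2-chloroethyl)-9-[(triisopropylsilyloxy)methyl]-1,4-dioxaspiro[4.4]non-6-en-6-yl}-3-methylhex-3-en-2-one
Conditions: 3-methylbut-3-en-2-one (excess), second-generation Hoveyda–Grubbs catalyst (cat.), CH2Cl2, 40 °C
Reagents that add atoms: 3-methylbut-3-en-2-one, CC(=O)C(C)=C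
Why: Olefin cross-metathesis of the unhindered terminal alkene with the 1,1-disubstituted enone should give the E trisubstituted enone (C4=C5 with C3, C2 and C18), the trisubstituted ring alkene being inert.

Step 14
Reactants: 21 (3E,6R)-6-(tert-butyldimethylsilyloxy)-6-{(8R,9R)-8-(2-chloroethyl)-9-[(triisopropylsilyloxy)methyl]-1,4-dioxaspiro[4.4]non-6-en-6-yl}-3-methylhex-3-en-2-one
Product: 22 2-iodoethyl analogue of 21
Conditions: NaI, NaHCO3, acetone, reflux
Reagents that add atoms: sodium iodide, [Na+].[I-]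
Why: Finkelstein exchange, driven by precipitation of NaCl, should convert the primary chloride into the iodide needed for zinc insertion.

Step 15
Reactants: 22 2-iodoethyl analogue of 21
Product: 23 2-(tert-butyldimethylsilyloxy)diene of 22 with the arm CH2=C(OTBS)–C(Me)=CH–CH2– (E)
Conditions: TBSOTf, Et3N, CH2Cl2, −78 → 0 °C
Reagents that add atoms: tert-butyldimethylsilyl triflate, CC(C)(C)[Si](C)(C)OS(=O)(=O)C(F)(F)F
Why: Soft kinetic enolisation of the methyl ketone at the α′-methyl group should give the cross-conjugated 2-silyloxydiene without changing the C4=C5 geometry, and it is done here because no second enolisable ketone is yet present.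

Step 16
Reactants: 23 2-(tert-butyldimethylsilyloxy)diene of 22; 6 S-ethyl (E)-2-methyl-3-(4,4,5,5-tetramethyl-1,3,2-dioxaborolan-2-yl)prop-2-enethioate
Product: 25 triene with the diene arm of 23 at C8 and the arm CH2CH2C(=O)C(Me)=CH–Bpin (E) at C13, via alkylzinc iodide 24 (not isolated)
Conditions: Zn dust (activated), DMA–THF, 40 °C; then 6, PdCl2(PPh3)2 (cat.), toluene, rt; H2O
Reagents that add atoms: none
Why: Zinc insertion into the primary iodide and palladium-catalysed Fukuyama coupling with the thioester should form the C9–C11 ketone under neutral conditions that spare the silyl dienol ether and the alkenylboronate and keep the E geometry of the dienophile.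

Step 17
Reactants: 25 triene with the diene arm of 23 at C8 and the arm CH2CH2C(=O)C(Me)=CH–Bpin (E) at C13
Product: 26 cycloadduct with rings A, B and D closed, C3=C4 silyl enol ether and C1–Bpin
Conditions: Me2AlCl (1.5 equiv), CH2Cl2 (1 mM, slow addition of 25), −78 → −20 °C; H2O
Reagents that add atoms: none
Why: Me2AlCl binds the C9 ketone and triggers a type 1 intramolecular Diels–Alder reaction (concerted but asynchronous with the C1–C2 bond leading, at the limit a Mukaiyama–Michael addition followed by ring closure) between the 2-silyloxydiene C2=C3–C4=C5 and the C10=C1 enone; the closest known reaction types are Lewis-acid-promoted cycloadditions of hindered 2-silyloxydienes with α-methyl enones and macrocyclising intramolecular Diels–Alder reactions that form nine- to fourteen-membered carbocycles. Ring A is closed as the six-membered ring of the [4+2] cycloaddition, and ring B as the ten-membered ring spanned by the eight-atom tether C6–C7–C8=C14–C13–C12–C11–C9, which the rigid 1,3-disubstituted cyclopentene turns back on itself. The cis relation of the C1 boryl group and the C10 methyl follows from the E geometry of the dienophile, and the trans ring fusion (H5 anti to the C10 methyl, C6 and C9 both equatorial) from the E geometry of C4=C5 together with the exo position of the C9 carbonyl, which is the intrinsic preference of α-methyl enones and the orientation the tether can span. The diene face should be relayed from C13 and C7: C13 fixes the cyclopentene face from which the C12 arm leaves, A(1,3) strain between the C4 methyl and C6 holds C7 out of the diene plane, and the arrangement with the C7 silyloxy group on the outside of the forming ring is the one expected to lead to 5R,10R and 1S. The step needs chemoselectivity for the C10=C1 enone and ring closure over intermolecular addition, secured by the ketal on ring D (no second activated alkene), the two-atom link that keeps the diene away from C8=C14, and high dilution; regiochemistry is fixed by the tether and matches the polarity of both partners.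

Step 18
Reactants: 26 cycloadduct with rings A, B and D closed, C3=C4 silyl enol ether and C1–Bpin
Product: 27 4,4-dimethyl-3-ketone of the cycloadduct
Conditions: TASF (1.2 equiv), MeI (excess), THF, −78 → −20 °C
Reagents that add atoms: iodomethane, CI
Why: Fluoride cleaves the silyl enol ether much faster than the alkyl silyl ethers and releases the C3–C4 enolate regiospecifically, which should be C-methylated at C4 before it equilibrates (alkylation of a fluoride-generated enolate), making C4 a non-stereogenic gem-dimethyl carbon.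

Step 19
Reactants: 27 4,4-dimethyl-3-ketone of the cycloadduct
Product: 29 C3 axial acetate (3S) with C1–Bpin, via lithium alkoxide 28 (not isolated)
Conditions: LiBH(s-Bu)3 (L-Selectride, 1.1 equiv), THF, −78 °C; then Ac2O, DMAP, −78 °C → rt
Reagents that add atoms: acetic anhydride, CC(=O)OC(C)=O
Why: The bulky hydride should attack the C3 cyclohexanone from the equatorial direction to give the axial alkoxide anti to the C10 methyl (the known outcome for 4,4-dimethyl-3-ketones), the α-quaternary C9 ketone in the ten-membered ring being far less reactive (I-strain), and the alkoxide is acetylated in the same flask.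

Step 20
Reactants: 29 C3 axial acetate (3S) with C1–Bpin
Product: 30 C1 alcohol (1S) with C3 acetate, C7 OTBS, C17 OTIPS and C15 ketal
Conditions: NaBO3·4H2O, THF–H2O, rt
Reagents that add atoms: sodium perborate, O=BO[O-].[Na+]
Why: Oxidation of the secondary alkylboronate proceeds by 1,2-migration with retention and should give the equatorial C1 alcohol cis to the C10 methyl, while the ketal keeps ring D free of an enone that alkaline peroxide would epoxidise.

Step 21
Reactants: 30 C1 alcohol (1S) with C3 acetate, C7 OTBS, C17 OTIPS and C15 ketal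
Product: 31 17-hydroxy-16,17-dihydro derivative of the target (1,7,17-triol)
Conditions: aq. HF (48%), MeCN, 0 °C → rt
Reagents that add atoms: water, O
Why: Aqueous HF should cleave both silyl ethers and hydrolyse the allylic dioxolane to the cyclopentenone (desilylation and acetal hydrolysis) without affecting the hindered acetate or the β-hydroxy ketone.

Step 22
Reactants: 31 17-hydroxy-16,17-dihydro derivative of the target (1,7,17-triol)
Product: 33 CNP0223751.1, via primary mesylate 32 (not isolated)
Conditions: MsCl (1.05 equiv), Et3N (3 equiv), CH2Cl2, −40 → 0 °C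
Reagents that add atoms: none
Why: Sulfonylation of the primary C17 alcohol is much faster than that of the two hindered secondary alcohols, and the β-mesyloxy ketone should eliminate at once under triethylamine (E1cB) to the exocyclic C16=C17 enone.

**Compound list**

1 | prop-2-yn-1-ol | C#CCO | starting material
2 | (E)-alkenylalane Me2Al–CH=C(Me)–CH2O–AlMe2 | C[Al](C)OC/C(C)=C/[Al](C)C | intermediate
3 | (E)-3-iodo-2-methylprop-2-en-1-ol | OC/C(C)=C/I | intermediate
4 | (E)-3-iodo-2-methylprop-2-enoic acid | OC(=O)/C(C)=C/I | intermediate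
5 | S-ethyl (E)-3-iodo-2-methylprop-2-enethioate | CCSC(=O)/C(C)=C/I | intermediate
6 | S-ethyl (E)-2-methyl-3-(4,4,5,5-tetramethyl-1,3,2-dioxaborolan-2-yl)prop-2-enethioate | CCSC(=O)/C(C)=C/B1OC(C)(C)C(C)(C)O1 | intermediate
7 | (S)-4-(tert-butyldimethylsilyloxy)cyclopent-2-en-1-one | O=C1C=C[C@@H](O[Si](C)(C)C(C)(C)C)C1 | starting material
8 | bromomagnesium enolate (C15–OMgBr, C15=C16) after vinyl addition | Br[Mg]OC1=C[C@H](C=C)[C@@H](O[Si](C)(C)C(C)(C)C)C1 | intermediate
9 | (2R,3S,4S)-4-(tert-butyldimethylsilyloxy)-2-(hydroxymethyl)-3-vinylcyclopentan-1-one | O=C1[C@@H](CO)[C@H](C=C)[C@@H](O[Si](C)(C)C(C)(C)C)C1 | intermediate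
10 | (2R,3S,4S)-4-(tert-butyldimethylsilyloxy)-2-[(triisopropylsilyloxy)methyl]-3-vinylcyclopentan-1-one | O=C1[C@@H](CO[Si](C(C)C)(C(C)C)C(C)C)[C@H](C=C)[C@@H](O[Si](C)(C)C(C)(C)C)C1 | intermediate
11 | (4R,5R)-5-[(triisopropylsilyloxy)methyl]-4-vinylcyclopent-2-en-1-one | O=C1C=C[C@@H](C=C)[C@@H]1CO[Si](C(C)C)(C(C)C)C(C)C | intermediate
12 | (4S,5R)-2-iodo-5-[(triisopropylsilyloxy)methyl]-4-vinylcyclopent-2-en-1-one | O=C1C(I)=C[C@@H](C=C)[C@@H]1CO[Si](C(C)C)(C(C)C)C(C)C | intermediate
13 | (8S,9R)-6-iodo-9-[(triisopropylsilyloxy)methyl]-8-vinyl-1,4-dioxaspiro[4.4]non-6-ene | IC1=C[C@@H](C=C)[C@H](CO[Si](C(C)C)(C(C)C)C(C)C)C12OCCO2 | intermediate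
14 | alkylzirconocene chloride (Zr on C11) | IC1=C[C@@H](CC[Zr](Cl)(C3C=CC=C3)C3C=CC=C3)[C@H](CO[Si](C(C)C)(C(C)C)C(C)C)C12OCCO2 | intermediate
15 | (8S,9R)-8-(2-chloroethyl)-6-iodo-9-[(triisopropylsilyloxy)methyl]-1,4-dioxaspiro[4.4]non-6-ene | IC1=C[C@@H](CCCl)[C@H](CO[Si](C(C)C)(C(C)C)C(C)C)C12OCCO2 | intermediate
16 | vinyllithium (Li on C8) | [Li]C1=C[C@@H](CCCl)[C@H](CO[Si](C(C)C)(C(C)C)C(C)C)C12OCCO2 | intermediate
17 | (8R,9R)-8-(2-chloroethyl)-9-[(triisopropylsilyloxy)methyl]-1,4-dioxaspiro[4.4]non-6-ene-6-carbaldehyde | O=CC1=C[C@@H](CCCl)[C@H](CO[Si](C(C)C)(C(C)C)C(C)C)C12OCCO2 | intermediate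
18 | diisopinocampheylborinate of 19 | C=CC[C@@H](OB([C@H]1C[C@H]2C[C@@H]([C@@H]1C)C2(C)C)[C@H]1C[C@H]2C[C@@H]([C@@H]1C)C2(C)C)C1=C[C@@H](CCCl)[C@H](CO[Si](C(C)C)(C(C)C)C(C)C)C12OCCO2 | intermediate
19 | (1R)-1-{(8R,9R)-8-(2-chloroethyl)-9-[(triisopropylsilyloxy)methyl]-1,4-dioxaspiro[4.4]non-6-en-6-yl}but-3-en-1-ol | C=CC[C@@H](O)C1=C[C@@H](CCCl)[C@H](CO[Si](C(C)C)(C(C)C)C(C)C)C12OCCO2 | intermediate
20 | C7 tert-butyldimethylsilyl ether of 19 | C=CC[C@@H](O[Si](C)(C)C(C)(C)C)C1=C[C@@H](CCCl)[C@H](CO[Si](C(C)C)(C(C)C)C(C)C)C12OCCO2 | intermediate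
21 | (3E,6R)-6-(tert-butyldimethylsilyloxy)-6-{(8R,9R)-8-(2-chloroethyl)-9-[(triisopropylsilyloxy)methyl]-1,4-dioxaspiro[4.4]non-6-en-6-yl}-3-methylhex-3-en-2-one | CC(=O)/C(C)=C/C[C@@H](O[Si](C)(C)C(C)(C)C)C1=C[C@@H](CCCl)[C@H](CO[Si](C(C)C)(C(C)C)C(C)C)C12OCCO2 | intermediate
22 | 2-iodoethyl analogue of 21 | CC(=O)/C(C)=C/C[C@@H](O[Si](C)(C)C(C)(C)C)C1=C[C@@H](CCI)[C@H](CO[Si](C(C)C)(C(C)C)C(C)C)C12OCCO2 | intermediate
23 | 2-(tert-butyldimethylsilyloxy)diene of 22 | C=C(O[Si](C)(C)C(C)(C)C)/C(C)=C/C[C@@H](O[Si](C)(C)C(C)(C)C)C1=C[C@@H](CCI)[C@H](CO[Si](C(C)C)(C(C)C)C(C)C)C12OCCO2 | intermediate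
24 | alkylzinc iodide (Zn on C11) | C=C(O[Si](C)(C)C(C)(C)C)/C(C)=C/C[C@@H](O[Si](C)(C)C(C)(C)C)C1=C[C@@H](CC[Zn]I)[C@H](CO[Si](C(C)C)(C(C)C)C(C)C)C12OCCO2 | intermediate
25 | triene: silyloxydiene arm at C8, (E)-β-boryl-α-methyl enone arm at C13 | C=C(O[Si](C)(C)C(C)(C)C)/C(C)=C/C[C@@H](O[Si](C)(C)C(C)(C)C)C1=C[C@@H](CCC(=O)/C(C)=C/B2OC(C)(C)C(C)(C)O2)[C@H](CO[Si](C(C)C)(C(C)C)C(C)C)C13OCCO3 | intermediate
26 | cycloadduct: rings A, B and D, C3=C4 silyl enol ether, C1–Bpin cis to C20, trans A/B fusion | CC(C)[Si](C(C)C)(C(C)C)OC[C@@H]1C2(OCCO2)C3=C[C@H]1CCC(=O)[C@@]1(C)[C@H](C[C@H]3O[Si](C)(C)C(C)(C)C)C(C)=C(O[Si](C)(C)C(C)(C)C)C[C@@H]1B4OC(C)(C)C(C)(C)O4 | intermediate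
27 | 4,4-dimethyl-3-ketone of the cycloadduct | CC(C)[Si](C(C)C)(C(C)C)OC[C@@H]1C2(OCCO2)C3=C[C@H]1CCC(=O)[C@@]1(C)[C@H](C[C@H]3O[Si](C)(C)C(C)(C)C)C(C)(C)C(=O)C[C@@H]1B4OC(C)(C)C(C)(C)O4 | intermediate
28 | lithium C3 alkoxide (axial) | CC(C)[Si](C(C)C)(C(C)C)OC[C@@H]1C2(OCCO2)C3=C[C@H]1CCC(=O)[C@@]1(C)[C@H](C[C@H]3O[Si](C)(C)C(C)(C)C)C(C)(C)[C@@H](O[Li])C[C@@H]1B4OC(C)(C)C(C)(C)O4 | intermediate
29 | C3 axial acetate with C1–Bpin | CC(C)[Si](C(C)C)(C(C)C)OC[C@@H]1C2(OCCO2)C3=C[C@H]1CCC(=O)[C@@]1(C)[C@H](C[C@H]3O[Si](C)(C)C(C)(C)C)C(C)(C)[C@@H](OC(C)=O)C[C@@H]1B4OC(C)(C)C(C)(C)O4 | intermediate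
30 | C1 alcohol with C3 acetate, C7 OTBS, C17 OTIPS, C15 ketal | CC(C)[Si](C(C)C)(C(C)C)OC[C@@H]1C2(OCCO2)C3=C[C@H]1CCC(=O)[C@@]1(C)[C@H](C[C@H]3O[Si](C)(C)C(C)(C)C)C(C)(C)[C@@H](OC(C)=O)C[C@@H]1O | intermediate
31 | 17-hydroxy-16,17-dihydro derivative of the target | OC[C@@H]1C(=O)C2=C[C@H]1CCC(=O)[C@@]1(C)[C@H](C[C@H]2O)C(C)(C)[C@@H](OC(C)=O)C[C@@H]1O | intermediate
32 | C17 primary mesylate of 31 | CS(=O)(=O)OC[C@@H]1C(=O)C2=C[C@H]1CCC(=O)[C@@]1(C)[C@H](C[C@H]2O)C(C)(C)[C@@H](OC(C)=O)C[C@@H]1O | intermediate
33 | CNP0223751.1, (1S,3S,5R,7R,10S,13R)-3-acetoxy-1,7-dihydroxy-8,9-seco-kaura-8(14),16-diene-9,15-dione | C=C1C(=O)C2=C[C@H]1CCC(=O)[C@@]1(C)[C@H](C[C@H]2O)C(C)(C)[C@@H](OC(C)=O)C[C@@H]1O | target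

**Step count and risks**

Total step count: 22. Longest linear sequence: 18 steps (steps 5–22, from 7).

Steps most likely to fail:

Step 17 (key step). The ten-membered ring may fail to close in competition with intermolecular addition, the aluminium Lewis acid may ionise the allylic ketal, or the diene may add through the wrong face. The fallback closes the two rings in two events. It sets out from 23 and 6: an intermolecular Me2AlCl-promoted Diels–Alder reaction at normal concentration should give the thioester cycloadduct F1 (ring A only). The remote C7 centre offers no facial control here, so the two facial isomers would have to be separated. Zinc insertion into the primary iodide of F1 and intramolecular Fukuyama coupling (PdCl2(PPh3)2, high dilution) would then close the ten-membered ketone and return to 26.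

Step 18. Proton transfer within the naked enolate (methylation at C2 or C11, O-methylation) or attack of fluoride on the alkyl silyl ethers or on boron may divert the reaction. The fallback avoids a free enolate. It sets out from 26: Simmons–Smith cyclopropanation (Et2Zn, CH2I2, CH2Cl2, 0 °C) of the silyl enol ether, the most electron-rich alkene, should give the siloxycyclopropane F2. Cleavage of its silyl ether with acetic-acid-buffered TBAF and base-induced opening of the cyclopropanol at the CH2–C3 bond (K2CO3, MeOH) would deliver the gem-dimethyl ketone and return to 27.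

Step 16. The silyl dienol ether may not survive zinc insertion, since the zinc iodide formed can act as a Lewis acid and cause hydrolysis or premature, unselective cycloaddition of 25. The fallback uses a lithium reagent and late borylation. It sets out from 23: iodine–lithium exchange (t-BuLi, Et2O, −78 °C) and addition to (E)-3-iodo-2-methylprop-2-enal F3 (from 3 with MnO2) should give the C9 allylic alcohol F4 as both epimers. MnO2 oxidation would give the β-iodo enone F5, and Miyaura borylation (B2pin2, PdCl2(PPh3)2, KOPh, toluene, 50 °C) would return to 25.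

Further compounds
F1 | step 17 | thioester cycloadduct (ring A closed, C10–C(=O)SEt, C1–Bpin, 2-iodoethyl at C13) | CCSC(=O)[C@@]1(C)[C@H](C[C@@H](O[Si](C)(C)C(C)(C)C)C2=C[C@@H](CCI)[C@H](CO[Si](C(C)C)(C(C)C)C(C)C)C23OCCO3)C(C)=C(O[Si](C)(C)C(C)(C)C)C[C@@H]1B4OC(C)(C)C(C)(C)O4
F2 | step 18 | siloxycyclopropane across C3–C4 of 26 (cyclopropane face not defined, both converge) | CC(C)[Si](C(C)C)(C(C)C)OC[C@@H]1C2(OCCO2)C3=C[C@H]1CCC(=O)[C@@]1(C)[C@H](C[C@H]3O[Si](C)(C)C(C)(C)C)C4(C)CC4(O[Si](C)(C)C(C)(C)C)C[C@@H]1B5OC(C)(C)C(C)(C)O5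
F3 | step 16 | (E)-3-iodo-2-methylprop-2-enal | O=C/C(C)=C/I
F4 | step 16 | C9 allylic alcohol (both C9 epimers) with (E)-vinyl iodide and silyloxydiene arm | C=C(O[Si](C)(C)C(C)(C)C)/C(C)=C/C[C@@H](O[Si](C)(C)C(C)(C)C)C1=C[C@@H](CCC(O)/C(C)=C/I)[C@H](CO[Si](C(C)C)(C(C)C)C(C)C)C12OCCO2
F5 | step 16 | (E)-β-iodo-α-methyl enone with silyloxydiene arm | C=C(O[Si](C)(C)C(C)(C)C)/C(C)=C/C[C@@H](O[Si](C)(C)C(C)(C)C)C1=C[C@@H](CCC(=O)/C(C)=C/I)[C@H](CO[Si](C(C)C)(C(C)C)C(C)C)C12OCCO2
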